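The furanone ring is read as a masked maleic anhydride: C2 (lactone carbonyl) and C5 (the carbon bearing the exocyclic CBr2) both sit on ring oxygen O1 at the carboxyl oxidation level, and C3(butyl)=C4(Br) is a cis-locked former alkyne. Everything rests on cutting C2–C3 and C4–C5 at once. The key step is a palladium-catalysed oxidative dicarbonylation in which hex-1-yne, two molecules of CO and water are joined around the ring core, forming both C–C bonds and both ring C–O bonds in one operation; its precursor is simply the terminal alkyne. Bromination–dehydrobromination then places Br at C4, and a site-selective dibromo-Wittig olefination converts the C5 carbonyl into C=CBr2.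

Key step: step 1

Remark: ring atoms are numbered as in furan-2(5H)-one (O1, C2 carbonyl, C3 butyl, C4 bromo, C5 dibromomethylidene). The target has no stereocentre and the exocyclic carbon carries two identical bromines, so no configuration has to be set.

Step 1
Reactants: 1 hex-1-yne; 2 carbon monoxide (two equivalents)
Product: 3 3-butylfuran-2,5-dione (butylmaleic anhydride)
Conditions: PdI2 (cat.), KI, CO/air (4:1, 20 atm), dioxane–H2O, 80 °C; then distillation
Reagents that add atoms: carbon monoxide, [C-]#[O+] (compound 2, incorporated twice); water, O (ring oxygen)
Why: PdI2, CO and water generate an I–Pd–CO2H species that adds syn across the triple bond of 1, and CO insertion into the resulting vinyl–palladium bond gives a (Z)-configured acylpalladium carboxylic acid, so each alkyne carbon gains one carbonyl carbon (ring bonds C2–C3 and C4–C5 of the later furanone). The cis carboxyl oxygen then captures the acylpalladium carbon in a 5-exo-trig acyl substitution that closes the anhydride ring and releases zerovalent palladium and HI, which air reoxidises via I2 to PdI2. The closest known reaction type is the PdI2/KI-catalysed oxidative dicarbonylation of terminal alkynes to maleic anhydrides in aqueous dioxane. No stereocentre is formed. The selectivity needed is cis double carbonylation over mono-carbonylation to the alk-2-ynoic acid and over reductive carbonylation to furanones; it is secured by the syn insertion (the only geometry that lets the ring close), the base-free iodide-rich medium and the oxidising atmosphere. Regiochemistry of the first insertion is immaterial because both alkyne carbons are carbonylated, and the butyl group simply stays on its alkyne carbon.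

Step 2
Reactants: 3 3-butylfuran-2,5-dione
Product: 5 3-bromo-4-butylfuran-2,5-dione, via trans-dibromide 4 (not isolated)
Conditions: Br2, AlBr3 (cat.), neat, 60 °C, dark; evaporate; then iPr2NEt, CH2Cl2, 0 °C
Reagents that add atoms: bromine, BrBr
Why: Bromination–dehydrobromination: Lewis-acid-assisted anti addition of Br2 to the electron-poor ring alkene should give 4, whose only ring hydrogen is α to a carbonyl and β to the tertiary bromide, so base-induced E1cB/E2 loss of HBr can only leave the surviving bromine on the former CH carbon (C4 of the later furanone), as in the known preparation of bromo(alkyl)maleic anhydrides and imides.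

Step 3
Reactants: 5 3-bromo-4-butylfuran-2,5-dione
Product: 6 4-bromo-3-butyl-5-(dibromomethylidene)furan-2(5H)-one
Conditions: PPh3 (2.4 equiv), CBr4 (1.2 equiv), CH2Cl2, 0 °C (ylide preformed); then 5, 0 °C to rt
Reagents that add atoms: carbon tetrabromide, BrC(Br)(Br)Br (delivers CBr2 through Ph3P=CBr2 made in the flask)
Why: Ramirez dibromo-Wittig olefination of a cyclic anhydride carbonyl, by analogy with the known dihalomethylenation of cyclic anhydrides and lactones: the preformed ylide should attack the carbonyl next to C–Br, which is inductively activated and less shielded, whereas the other carbonyl is a vinylogous acyl bromide damped by bromine lone-pair donation and flanked by the butyl group; the new exocyclic carbon bears two identical bromines, so no alkene geometry arises.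

Compound list
1 | hex-1-yne | CCCCC#C | starting material
2 | carbon monoxide | [C-]#[O+] | starting material
3 | 3-butylfuran-2,5-dione (butylmaleic anhydride) | CCCCC1=CC(=O)OC1=O | intermediate
4 | rac-(3R,4R)-3,4-dibromo-3-butyloxolane-2,5-dione (trans-dibromide, one enantiomer drawn) | CCCC[C@]1(Br)[C@H](Br)C(=O)OC1=O | intermediate (not isolated)
5 | 3-bromo-4-butylfuran-2,5-dione | CCCCC1=C(Br)C(=O)OC1=O | intermediate
6 | 4-bromo-3-butyl-5-(dibromomethylidene)furan-2(5H)-one | CCCCC1=C(Br)C(=C(Br)Br)OC1=O | target

Total step count: 3. Longest linear sequence: 3 steps.

Steps most likely to fail

1. Step 3. The ylide may attack the wrong anhydride carbonyl (insufficient site selectivity between the two C=O groups), or phosphorus nucleophiles may displace the ring bromide by addition–elimination. The fallback fixes the regiochemistry by the order of bond formation instead of by carbonyl discrimination; it sets out from 1 and comes back to the route at 6. Cobalt-catalysed phase-transfer carbonylation of 1 with MeI and CO (Co2(CO)8 cat., cetyltrimethylammonium bromide, benzene/aq. NaOH, rt) should proceed through acetylcobalt tetracarbonyl, MeC(O)Co(CO)4. The acyl group adds to the terminal alkyne carbon and CO enters at the internal one, giving 3-butyl-5-hydroxy-5-methylfuran-2(5H)-one F1, so the future exocyclic carbon is already attached to C5. Addition of Br2 (CH2Cl2, rt) to the ring alkene gives 3,4-dibromo-3-butyl-5-hydroxy-5-methyloxolan-2-one F2. Et3N at 0 °C then removes HBr (the hydrogen α to the masked ketone, the bromide β to it) to give 4-bromo-3-butyl-5-hydroxy-5-methylfuran-2(5H)-one F3. Acid-catalysed bromination (Br2, HBr/AcOH, 50 °C) of the methyl ketone of its ring-opened tautomer, the only enolisable position left, gives 4-bromo-3-butyl-5-(dibromomethyl)-5-hydroxyfuran-2(5H)-one F4. Dehydration with P2O5 (CH2Cl2, reflux) delivers 6.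

2. Step 2. Electrophilic addition to the electron-poor ring alkene may be sluggish, allowing radical substitution in the butyl chain to compete, and the amine may cause tautomerisation to the butylidene isomer or ring opening during HBr loss. The fallback moves the bromination to the free diacid and removes the amine; it sets out from 3 and comes back at 5. Hydrolysis (H2O/THF, 50 °C) gives (Z)-2-butylbut-2-enedioic acid F5. Ionic addition of Br2 in water at rt gives 2,3-dibromo-2-butylbutanedioic acid F6. Heating in Ac2O closes the anhydride and expels HBr thermally to give 5.

3. Step 1. In the aqueous medium the organopalladium intermediates may be diverted into hydride (water-gas-shift) chemistry, giving reduced furanone-type products or ring-opened diacid, with precipitation of palladium metal. The fallback separates C–C bond formation from ring closure; it sets out from 1 and comes back at 3. Water-free oxidative dimethoxycarbonylation (PdI2 cat., KI, CO/air, MeOH, 60 °C) through a methoxycarbonylpalladium species gives dimethyl (Z)-2-butylbut-2-enedioate F7. Acidic hydrolysis (aq. HCl/AcOH, reflux) followed by distillation closes the cis-diacid to 3.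

Further compounds
F1 | step 3 | 3-butyl-5-hydroxy-5-methylfuran-2(5H)-one (racemic) | CCCCC1=CC(C)(O)OC1=O
F2 | step 3 | 3,4-dibromo-3-butyl-5-hydroxy-5-methyloxolan-2-one (diastereomer mixture) | CCCCC1(Br)C(Br)C(C)(O)OC1=O
F3 | step 3 | 4-bromo-3-butyl-5-hydroxy-5-methylfuran-2(5H)-one (racemic) | CCCCC1=C(Br)C(C)(O)OC1=O
F4 | step 3 | 4-bromo-3-butyl-5-(dibromomethyl)-5-hydroxyfuran-2(5H)-one (racemic) | CCCCC1=C(Br)C(O)(C(Br)Br)OC1=O
F5 | step 2 | (Z)-2-butylbut-2-enedioic acid | OC(=O)/C=C(/CCCC)C(=O)O
F6 | step 2 | 2,3-dibromo-2-butylbutanedioic acid (diastereomer mixture) | CCCCC(Br)(C(=O)O)C(Br)C(=O)O
F7 | step 1 | dimethyl (Z)-2-butylbut-2-enedioate | COC(=O)/C=C(/CCCC)C(=O)OC
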